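**Retrosynthetic overview**

1. Target 13 ⇐ oxidation of the C15 alcohol, acetylation of the 3α-alcohol, and reagent-controlled reduction of a 3-ketone.
2. Rings A and B are made in one step: the 3-oxo-19-ester decalin with its C17 methylene ⇐ an acyclic (E,E)-polyene β-keto ester, by Mn(OAc)3/Cu(OAc)2 oxidative radical bicyclisation (C4–C5 bond, then C10–C9 bond, then loss of H from C17).
3. The terminal olefin of the polyene is already the (13R,14R)-oxirane of the target, so the cascade stops after ring B.
4. β-Keto ester ⇐ dianion of methyl 2-methylacetoacetate + an ω-bromo-2,3-epoxyfarnesyl silyl ether ⇐ (2E,6E)-farnesol by Sharpless epoxidation and allylic oxidation.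
5. Ring order: oxirane (step 1), then ring A and ring B together (step 6).

Assumption: labdane numbering is used for ring compounds, and the target is read as methyl (3R,4R,5R,9S,10R,13R,14S)-3-acetoxy-13,14-epoxy-15-oxolabd-8(17)-en-19-oate (3α-OAc axial, 4β-CO2Me axial, 4α-Me, 5α-H, 9α-H, 10β-Me, trans-oxirane).

Note on the ring configuration: the oxirane is too far from the reacting olefins to steer the bicyclisation, so step 6 delivers 9 as one half of a 1:1 pair with the diastereomer of opposite ring configuration (4S,5S,9R,10S; same oxirane). The pair is not separable at the ketone stage. It is taken into step 7, where the reagent-controlled reduction makes the two ring series differ at C3 (axial versus equatorial alcohol), and only the alcohol of the wanted series is isolated. The unwanted ring series is a by-product that is discarded there and plays no further part.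

**Route**

Step 1
Reactants: 1 (2E,6E)-farnesol
Product: 2 [(2R,3R)-3-[(3E)-4,8-dimethylnona-3,7-dien-1-yl]-3-methyloxiran-2-yl]methanol ((2R,3R)-2,3-epoxyfarnesol)
Conditions: Ti(OiPr)4 (5 mol%), D-(−)-diethyl tartrate (7 mol%), t-BuOOH (decane), 4 Å MS, CH2Cl2, −20 °C
Reagents that add atoms: tert-butyl hydroperoxide, CC(C)(C)OO
Why: Sharpless asymmetric epoxidation: the Ti(OiPr)4/diethyl tartrate complex binds the allylic alcohol so only the C2=C3 olefin reacts, and D-(−)-tartrate delivers oxygen to the face that gives the (2R,3R)-oxirane (the future C13 and C14) in about 95% ee.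

Step 2
Reactants: 2 (2R,3R)-2,3-epoxyfarnesol
Product: 3 tert-butyl{[(2R,3R)-3-[(3E)-4,8-dimethylnona-3,7-dien-1-yl]-3-methyloxiran-2-yl]methoxy}diphenylsilane
Conditions: TBDPSCl, imidazole, CH2Cl2, 0 °C → rt
Reagents that add atoms: tert-butyl(chloro)diphenylsilane, CC(C)(C)[Si](Cl)(c1ccccc1)c1ccccc1
Why: Silyl ether protection of the primary alcohol; TBDPS is chosen because it survives AcOH, enolates and hydride reagents later, and no stereocentre is touched.

Step 3
Reactants: 3 the TBDPS ether of epoxyfarnesol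
Product: 4 (2E,6E)-9-[(2R,3R)-3-{[(tert-butyldiphenylsilyl)oxy]methyl}-2-methyloxiran-2-yl]-2,6-dimethylnona-2,6-dien-1-ol
Conditions: SeO2 (0.3 equiv), salicylic acid (0.1 equiv), t-BuOOH (3 equiv), CH2Cl2, 0 °C → rt, stopped near 60% conversion
Reagents that add atoms: selenium dioxide, O=[Se]=O (delivers the oxygen; regenerated by tert-butyl hydroperoxide, CC(C)(C)OO)
Why: Sharpless–Umbreit allylic oxidation (ene reaction then [2,3]-sigmatropic shift) is selective for the (E)-methyl of the terminal isopropylidene unit and keeps the (E) geometry; unreacted 3 is recycled.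

Step 4
Reactants: 4 the ω-allylic alcohol
Product: 5 tert-butyl{[(2R,3R)-3-[(3E,7E)-9-bromo-4,8-dimethylnona-3,7-dien-1-yl]-3-methyloxiran-2-yl]methoxy}diphenylsilane
Conditions: CBr4, PPh3, CH2Cl2, −20 → 0 °C
Reagents that add atoms: carbon tetrabromide, BrC(Br)(Br)Br
Why: Appel bromination of the primary allylic alcohol by SN2 displacement under neutral conditions that spare the oxirane and both olefin geometries.

Step 5
Reactants: 5 the allylic bromide; 6 methyl 2-methyl-3-oxobutanoate
Product: 8 methyl (6E,10E)-2,6,10-trimethyl-3-oxo-13-[(2R,3R)-3-{[(tert-butyldiphenylsilyl)oxy]methyl}-2-methyloxiran-2-yl]trideca-6,10-dienoate, via dienolate dianion 7 (not isolated)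
Conditions: 6 (1.6 equiv), NaH (1.6 equiv), THF, 0 °C; n-BuLi (1.5 equiv), 0 °C; then 5, 0 °C, 30 min; aq NH4Cl
Reagents that add atoms: none
Why: Huckin–Weiler dianion alkylation: the terminal (γ) carbanion of 7 displaces the allylic bromide by SN2 and leaves the α-methyl β-keto ester intact (C2 epimers, irrelevant because this carbon becomes the radical centre).

Step 6
Reactants: 8 the epoxy-polyene β-keto ester
Product: 9 methyl (4R,5R,9S,10R,13R,14R)-15-[(tert-butyldiphenylsilyl)oxy]-13,14-epoxy-3-oxolabd-8(17)-en-19-oate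
Conditions: Mn(OAc)3·2H2O (2.2 equiv), Cu(OAc)2·H2O (1.0 equiv), KOAc (2 equiv), degassed AcOH, 25 °C
Reagents that add atoms: none
Why: Snider-type oxidative free-radical polyene cyclisation: Mn(OAc)3 generates the α,α-dicarbonyl radical, which closes ring A then ring B by two 6-endo additions through a chair–chair array of the (E,E)-diene (CO2Me axial and cis to the C10 methyl, 5α-H, 9α-H, trans-decalin), Cu(OAc)2 turns the tertiary C8 radical into the C17 methylene, and the cascade stops because the third olefin is already the oxirane; since the oxirane cannot bias the ring faces, 9 is obtained as half of a 1:1 pair with its ring diastereomer and is used as that pair.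

Step 7
Reactants: 9 the 3-ketone (as obtained in step 6, still accompanied by its ring diastereomer)
Product: 10 methyl (3R,4R,5R,9S,10R,13R,14R)-15-[(tert-butyldiphenylsilyl)oxy]-13,14-epoxy-3-hydroxylabd-8(17)-en-19-oate (3α-OH, axial; isolated as a single diastereomer on silica)
Conditions: (S)-Me-CBS oxazaborolidine [(S)-1-methyl-3,3-diphenyltetrahydro-1H,3H-pyrrolo[1,2-c][1,3,2]oxazaborole] (0.5 equiv), catecholborane (2.5 equiv), toluene, −78 → −30 °C; chromatography
Reagents that add atoms: none
Why: Corey–Bakshi–Shibata reduction under reagent control: the catalyst distinguishes quaternary C4 from the C2 methylene and sets C3 as (R) in both ring series, which is the axial 3α-alcohol for 9 but the equatorial alcohol for the accompanying ring diastereomer, so the two alcohols differ in polarity and shape, the unwanted one is removed by chromatography, and the absolute ring configuration of 10 is secured in the same operation; catecholborane leaves the olefin, ester and oxirane alone.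

Step 8
Reactants: 10 the 3α-alcohol
Product: 11 methyl (3R,4R,5R,9S,10R,13R,14R)-3-acetoxy-15-[(tert-butyldiphenylsilyl)oxy]-13,14-epoxylabd-8(17)-en-19-oate
Conditions: Ac2O, DMAP, pyridine, 40 °C
Reagents that add atoms: acetic anhydride, CC(=O)OC(C)=O
Why: DMAP-catalysed acylation of the hindered axial alcohol, with retention at C3.

Step 9
Reactants: 11 the silyl ether acetate
Product: 12 methyl (3R,4R,5R,9S,10R,13R,14R)-3-acetoxy-13,14-epoxy-15-hydroxylabd-8(17)-en-19-oate
Conditions: Bu4NF, AcOH (1:1), THF, 0 °C → rt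
Reagents that add atoms: none
Why: Fluoride desilylation buffered with AcOH, so that neither Payne rearrangement of the epoxy alcohol nor acetate cleavage occurs.

Step 10
Reactants: 12 the epoxy alcohol
Product: 13 methyl (3R,4R,5R,9S,10R,13R,14S)-3-acetoxy-13,14-epoxy-15-oxolabd-8(17)-en-19-oate (target)
Conditions: Dess–Martin periodinane, pyridine, CH2Cl2, 0 °C → rt
Reagents that add atoms: none
Why: Dess–Martin oxidation of the primary epoxy alcohol to the epoxy aldehyde under buffered conditions; C14 keeps its geometry and only its descriptor changes from R to S.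

**Compound list**

1 | (2E,6E)-farnesol | CC(C)=CCC/C(C)=C/CC/C(C)=C/CO | starting material
2 | (2R,3R)-2,3-epoxyfarnesol | CC(C)=CCC/C(C)=C/CC[C@@]1(C)O[C@@H]1CO | intermediate
3 | TBDPS ether of 2 | CC(C)=CCC/C(C)=C/CC[C@@]1(C)O[C@@H]1CO[Si](c1ccccc1)(c1ccccc1)C(C)(C)C | intermediate
4 | (2E,6E)-9-[(2R,3R)-3-{[(tert-butyldiphenylsilyl)oxy]methyl}-2-methyloxiran-2-yl]-2,6-dimethylnona-2,6-dien-1-ol | OC/C(C)=C/CC/C(C)=C/CC[C@@]1(C)O[C@@H]1CO[Si](c1ccccc1)(c1ccccc1)C(C)(C)C | intermediate
5 | allylic bromide corresponding to 4 | BrC/C(C)=C/CC/C(C)=C/CC[C@@]1(C)O[C@@H]1CO[Si](c1ccccc1)(c1ccccc1)C(C)(C)C | intermediate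
6 | methyl 2-methyl-3-oxobutanoate | COC(=O)C(C)C(C)=O | starting material
7 | sodium lithium dienolate (dianion) of 6 | [Li+].[Na+].C=C([O-])C(C)=C([O-])OC | intermediate
8 | methyl (6E,10E)-2,6,10-trimethyl-3-oxo-13-[(2R,3R)-3-{[(tert-butyldiphenylsilyl)oxy]methyl}-2-methyloxiran-2-yl]trideca-6,10-dienoate | COC(=O)C(C)C(=O)CC/C(C)=C/CC/C(C)=C/CC[C@@]1(C)O[C@@H]1CO[Si](c1ccccc1)(c1ccccc1)C(C)(C)C | intermediate
9 | methyl (4R,5R,9S,10R,13R,14R)-15-[(tert-butyldiphenylsilyl)oxy]-13,14-epoxy-3-oxolabd-8(17)-en-19-oate | C=C1CC[C@@H]2[C@](C)(CCC(=O)[C@]2(C)C(=O)OC)[C@H]1CC[C@@]1(C)O[C@@H]1CO[Si](c1ccccc1)(c1ccccc1)C(C)(C)C | intermediate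
10 | methyl (3R,4R,5R,9S,10R,13R,14R)-15-[(tert-butyldiphenylsilyl)oxy]-13,14-epoxy-3-hydroxylabd-8(17)-en-19-oate (3α-OH) | C=C1CC[C@@H]2[C@](C)(CC[C@@H](O)[C@]2(C)C(=O)OC)[C@H]1CC[C@@]1(C)O[C@@H]1CO[Si](c1ccccc1)(c1ccccc1)C(C)(C)C | intermediate
11 | methyl (3R,4R,5R,9S,10R,13R,14R)-3-acetoxy-15-[(tert-butyldiphenylsilyl)oxy]-13,14-epoxylabd-8(17)-en-19-oate | C=C1CC[C@@H]2[C@](C)(CC[C@@H](OC(C)=O)[C@]2(C)C(=O)OC)[C@H]1CC[C@@]1(C)O[C@@H]1CO[Si](c1ccccc1)(c1ccccc1)C(C)(C)C | intermediate
12 | methyl (3R,4R,5R,9S,10R,13R,14R)-3-acetoxy-13,14-epoxy-15-hydroxylabd-8(17)-en-19-oate | C=C1CC[C@@H]2[C@](C)(CC[C@@H](OC(C)=O)[C@]2(C)C(=O)OC)[C@H]1CC[C@@]1(C)O[C@@H]1CO | intermediate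
13 | methyl (3R,4R,5R,9S,10R,13R,14S)-3-acetoxy-13,14-epoxy-15-oxolabd-8(17)-en-19-oate | C=C1CC[C@@H]2[C@](C)(CC[C@@H](OC(C)=O)[C@]2(C)C(=O)OC)[C@H]1CC[C@@]1(C)O[C@@H]1C=O | target

**Step count and risks**

Total steps: 10. Longest linear sequence: 10 steps (1 → 13); 6 is bought and used directly.

Stereochemical purity: the enantiomer of 13 would need both the antipodal oxirane and the wrong ring series, so it is negligible. The few per cent of 13,14-bis-epimer that come from the antipodal oxirane of step 1 are removed by HPLC or crystallisation at 12 or 13.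

Steps most likely to fail:

1. Step 6 (bicyclisation). The oxirane may be opened in AcOH, or its oxygen may capture cationic character at C8. Some Δ7/Δ8 olefin isomers and tertiary acetate are also expected. Fallback, from 8 back to 9: 8 is selenenylated (NaH, PhSeCl, THF, 0 °C) to the α-phenylselanyl β-keto ester F1. Sunlamp irradiation of F1 in benzene at 20 °C, with no acid and no metal salt, runs the same free-radical bicyclisation as a phenylselanyl group-transfer chain. It gives the 8α-phenylselanyl labdanone F2 and its ring-antipodal diastereomer F3. H2O2/pyridine in CH2Cl2 at 0 °C then gives the selenoxides; the equatorial selenoxide in the rigid decalin should eliminate mainly towards C17 and return 9, again accompanied by its ring diastereomer, which is removed in step 7 as before.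

2. Step 7 (reagent-controlled reduction). The catalyst may not override the intrinsic facial bias of the hindered ring ketone, or 9 may react too slowly. Fallback, from 9 (as the pair obtained in step 6) back to 10: the material is reduced with LiBH(s-Bu)3 in THF at −78 °C. This bulky hydride attacks from the equatorial side under substrate control and gives 10 together with the axial alcohol F4 that arises from the ring diastereomer of 9. The two are separated by preparative HPLC on a cellulose tris(3,5-dimethylphenylcarbamate) phase, and 10 rejoins the route.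

3. Step 3 (allylic oxidation). Yield is typically modest, with over-oxidation to the enal and some attack at the internal olefin. Fallback, from 3 back to 4: cross-metathesis of 3 with methacrolein (second-generation Hoveyda–Grubbs catalyst, RuCl2(H2IMes)(=CH-C6H4-2-OiPr), CH2Cl2, 40 °C) exchanges the terminal isopropylidene group and gives the (E)-enal F5. Luche reduction (NaBH4, CeCl3·7H2O, MeOH, 0 °C) then gives 4.

**Further compounds**

F1 | step 6 | methyl (6E,10E)-2,6,10-trimethyl-3-oxo-2-(phenylselanyl)-13-[(2R,3R)-3-{[(tert-butyldiphenylsilyl)oxy]methyl}-2-methyloxiran-2-yl]trideca-6,10-dienoate | COC(=O)C(C)([Se]c1ccccc1)C(=O)CC/C(C)=C/CC/C(C)=C/CC[C@@]1(C)O[C@@H]1CO[Si](c1ccccc1)(c1ccccc1)C(C)(C)C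
F2 | step 6 | methyl (13R,14R)-15-[(tert-butyldiphenylsilyl)oxy]-13,14-epoxy-3-oxo-8α-(phenylselanyl)labdan-19-oate (ring configuration of 9; 17-methyl β) | C[C@@]1([Se]c3ccccc3)CC[C@@H]2[C@](C)(CCC(=O)[C@]2(C)C(=O)OC)[C@H]1CC[C@@]1(C)O[C@@H]1CO[Si](c1ccccc1)(c1ccccc1)C(C)(C)C
F3 | step 6 | ring-antipodal diastereomer of F2 (ring configuration opposite to 9, same oxirane) | C[C@]1([Se]c3ccccc3)CC[C@H]2[C@@](C)(CCC(=O)[C@@]2(C)C(=O)OC)[C@@H]1CC[C@@]1(C)O[C@@H]1CO[Si](c1ccccc1)(c1ccccc1)C(C)(C)C
F4 | step 7 | methyl (3S,4S,5S,9R,10S,13R,14R)-15-[(tert-butyldiphenylsilyl)oxy]-13,14-epoxy-3-hydroxylabd-8(17)-en-19-oate (axial alcohol of the ring series opposite to 9) | C=C1CC[C@H]2[C@@](C)(CC[C@H](O)[C@@]2(C)C(=O)OC)[C@@H]1CC[C@@]1(C)O[C@@H]1CO[Si](c1ccccc1)(c1ccccc1)C(C)(C)C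
F5 | step 3 | (2E,6E)-9-[(2R,3R)-3-{[(tert-butyldiphenylsilyl)oxy]methyl}-2-methyloxiran-2-yl]-2,6-dimethylnona-2,6-dienal | O=C/C(C)=C/CC/C(C)=C/CC[C@@]1(C)O[C@@H]1CO[Si](c1ccccc1)(c1ccccc1)C(C)(C)C
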